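Over 40 h a kinetic resolution can stop short of its clock, so I ask first what the charge allows.

left-handed substrate 0.050 M; partner 1.00 equiv (fed, over 1.5 min); precatalyst 0.25 mol%; right-handed substrate 0.050 M; time 40 h; the fed solution adds 1.0 times the starting volume

    partner + catalyst + left-handed substrate → catalyst + left-handed product (k1 = 787 M⁻² s⁻¹)
    partner + catalyst + right-handed substrate → catalyst + right-handed product (k2 = 5.32 M⁻² s⁻¹)
    partner + precatalyst → catalyst + spent reagent (k3 = 0.0696 M⁻¹ s⁻¹)
    partner → decomposition product (k4 = 1.85 × 10⁻⁶ s⁻¹)

- catalyst is single-handed; left-handed substrate and right-handed substrate are mirror images of each other, charged as a racemate, each of them at the stated concentration
- amounts are per litre of the starting volume; all of the dose is in the solution fed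
- the reaction counts as stopped when no species that holds the left-handed substrate and right-handed substrate together changes by six tenths of a point or more over the second half of the time
- run time (flask): 40 h

- why nothing more happens at 40 h, or that something still does (forward and back rates have come level / all of the left-handed substrate has reacted / the partner has run out first / no working catalyst is left / it is still moving)
- how much of the left-handed substrate and right-handed substrate together has reacted by 40 h
- how much left-handed product there is at 40 h, in percent of the left-handed substrate and right-handed substrate together charged
- how much right-handed substrate there is at 40 h, in percent of the left-handed substrate and right-handed substrate together charged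

Both substrates react with the same partner on the same catalyst, so at any moment their rates stand as k1·c(left-handed substrate) to k2·c(right-handed substrate), and the comparison starts from the selectivity factor s = k1/k2 = 148. That ratio drifts down as c(left-handed substrate) falls, and integrating it gives the rule I carry for substrates consumed by these two steps: the fraction of right-handed substrate left equals the fraction of left-handed substrate left raised to the power 1/s.

I read the partner as 1.00 equiv on the left-handed substrate, and I neglect steps 3 and 4, so the two lost fractions add up to one. The fraction x of left-handed substrate left, being small, then nearly obeys x = ln(1/x)/s, which I iterate from ln(s)/s = 3.38% through 2.29% to 2.55%.

Taking the precatalyst as wholly activated, with catalyst at 6.25 × 10⁻⁵ M after dilution, I reckon the first half of the left-handed substrate to take about 0.226 h, far shorter than the 100 h half-life of partner by step 4. I therefore expect the partner, charged at 1.00 equiv, to run out first, with about 48.7% each of left-handed product and right-handed substrate.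

The forecast, on the reading “I take equiv and mol% on the racemate”, which differs from mine, gives it is still moving, 83.1% conversion, 50% left-handed product and 16.9% right-handed substrate.

The flask gives the partner has run out first, 49.6% conversion, 48.4% left-handed product and 48.8% right-handed substrate.

In this flask the partner stands at 0% of its charge at 40.0 h, less than the 98% of right-handed substrate left, and no substrate or product share moves by more than 0.055 percentage points over the second half of the time. Raising the 3.2% of left-handed substrate left in this flask to the power 1/s gives 97.7%, against that 98%. The neighbour flask with 0.400 equiv of partner keeps 61% of its left-handed substrate, so the rule gives 99.7% of right-handed substrate, and that flask holds 99.7%.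

The rate constants were drawn at random within sensible limits; the run is a simulation.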